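**Plan**
- Three olefins of the target each lie one metathesis away from a terminal vinyl group. They are the cis C3''=C4'' bond of the 2,2-dimethylpyran ring D (between the quaternary ether carbon C2'' and aromatic C5' of ring B) and the trisubstituted olefins of the prenyl chains on C6 and C8 of ring A.
- After removal of two silyl ethers, these three C=C bonds are cut together. This leaves a 6,8-diallyl-5'-vinyl-4'-(1,1-dimethylallyloxy)flavanone and 2-methylbut-2-ene.
- Ring C is opened at O1–C2 (Mitsunobu etherification) and at C2–C3 (aldol addition) into a ring A acetophenone and a ring B benzaldehyde.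
- The ring A allyl groups come from a double Claisen rearrangement of phloroacetophenone bis-allyl ether. On ring B the vinyl group comes from a Stille coupling at C5 and the tertiary allyl ether from a palladium-catalysed O-allylation.
- In the forward direction rings A and B are bought, ring C closes in step 9 and ring D in step 11.
- The only stereocentre, C2 (S), is first made racemic and then secured by a rhodium-catalysed transfer-hydrogenative kinetic resolution of the flavanone. All later steps are neutral or acid-buffered.

Key step: step 11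

Assumption: the (R,R)-configured transfer-hydrogenation catalyst is taken to consume the (2R)-flavanone, giving the 2,4-cis (2R,4R)-alcohol, as the usual sense of induction for aryl ketones predicts; if the sense is opposite, the (S,S)-catalyst is used instead.

**Step 1**
Reactants: 1 2,4,6-trihydroxyacetophenone; 2 allyl bromide
Product: 3 1-[2,4-bis(allyloxy)-6-hydroxyphenyl]ethanone
Conditions: 2 (2.1 equiv), K2CO3 (2.2 equiv), acetone, reflux
Reagents that add atoms: allyl bromide (2), C=CCBr
Why: Williamson etherification; the hydroxyl that is hydrogen-bonded to the acetyl oxygen is much less nucleophilic than the other two, so alkylation should stop at the bis-ether.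

**Step 2**
Reactants: 3 1-[2,4-bis(allyloxy)-6-hydroxyphenyl]ethanone
Product: 4 1-(3,5-diallyl-2,4,6-trihydroxyphenyl)ethanone
Conditions: N,N-diethylaniline, 200 °C, sealed vessel, argon
Reagents that add atoms: none
Why: Double aromatic Claisen rearrangement; C3 and C5 are the only free ring carbons, so ortho shifts and any ortho shift followed by a Cope shift converge on the same 3,5-diallyl product, and the allyl unit looks the same after each allylic inversion.

**Step 3**
Reactants: 4 1-(3,5-diallyl-2,4,6-trihydroxyphenyl)ethanone
Product: 5 1-[3,5-diallyl-4-(tert-butyldimethylsilyloxy)-2,6-dihydroxyphenyl]ethanone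
Conditions: TBSCl (1.05 equiv), imidazole (2.2 equiv), DMF, 0 °C
Reagents that add atoms: tert-butyldimethylsilyl chloride, CC(C)(C)[Si](C)(C)Cl
Why: Selective silylation of the most acidic phenol; the C4 hydroxyl is para to the acetyl group and free of chelation, whereas both ortho hydroxyls are engaged with or crowded by the carbonyl group.

**Step 4**
Reactants: 6 5-bromo-2,4-dihydroxybenzaldehyde; 7 tributyl(vinyl)stannane
Product: 8 2,4-dihydroxy-5-vinylbenzaldehyde
Conditions: 7 (1.2 equiv), Pd(PPh3)4 (5 mol %), 2,6-di-tert-butyl-4-methylphenol (trace), 1,4-dioxane, 100 °C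
Reagents that add atoms: tributyl(vinyl)stannane (7), C=C[Sn](CCCC)(CCCC)CCCC
Why: Stille coupling; it runs without base, so the phenols stay protonated, the aryl bromide keeps its reactivity towards zerovalent palladium, and the aldehyde is untouched.

**Step 5**
Reactants: 9 2-methylbut-3-en-2-ol
Product: 11 tert-butyl (2-methylbut-3-en-2-yl) carbonate, via lithium 2-methylbut-3-en-2-olate 10 (not isolated)
Conditions: n-BuLi (1.05 equiv), THF, −78 to 0 °C; then Boc2O (1.05 equiv), 0 °C to rt
Reagents that add atoms: di-tert-butyl dicarbonate, CC(C)(C)OC(=O)OC(=O)OC(C)(C)C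
Why: O-Acylation of a tertiary lithium alkoxide by Boc2O, the usual way to tertiary allylic carbonates that do not form cleanly under amine catalysis.

**Step 6**
Reactants: 8 2,4-dihydroxy-5-vinylbenzaldehyde; 11 tert-butyl (2-methylbut-3-en-2-yl) carbonate
Product: 12 2-hydroxy-4-(2-methylbut-3-en-2-yloxy)-5-vinylbenzaldehyde
Conditions: 11 (1.3 equiv), Pd(PPh3)4 (5 mol %), THF, 0 °C, stopped at full conversion of 8
Reagents that add atoms: carbonate 11, CC(C)(C)OC(=O)OC(C)(C)C=C
Why: Tsuji–Trost O-allylation; zerovalent palladium ionises the carbonate, the released tert-butoxide deprotonates the more acidic, non-chelated C4 phenol, and at low temperature the phenoxide attacks the more substituted terminus of the 1,1-dimethylallyl complex under kinetic control to give the tertiary ether.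

**Step 7**
Reactants: 12 2-hydroxy-4-(2-methylbut-3-en-2-yloxy)-5-vinylbenzaldehyde
Product: 13 2-(tert-butyldimethylsilyloxy)-4-(2-methylbut-3-en-2-yloxy)-5-vinylbenzaldehyde
Conditions: TBSCl (1.3 equiv), imidazole (2.5 equiv), DMF, rt
Reagents that add atoms: tert-butyldimethylsilyl chloride, CC(C)(C)[Si](C)(C)Cl
Why: Standard silylation of a salicylaldehyde-type phenol, done under mild base at room temperature so that the tertiary allyl aryl ether neither ionises nor undergoes Claisen rearrangement.

**Step 8**
Reactants: 5 1-[3,5-diallyl-4-(tert-butyldimethylsilyloxy)-2,6-dihydroxyphenyl]ethanone; 13 2-(tert-butyldimethylsilyloxy)-4-(2-methylbut-3-en-2-yloxy)-5-vinylbenzaldehyde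
Product: 15 rac-1-[3,5-diallyl-4-(tert-butyldimethylsilyloxy)-2,6-dihydroxyphenyl]-3-[2-(tert-butyldimethylsilyloxy)-4-(2-methylbut-3-en-2-yloxy)-5-vinylphenyl]-3-hydroxypropan-1-one, via trilithium enolate 14 (not isolated)
Conditions: 5, LiN(SiMe3)2 (3.1 equiv), THF, −78 to −20 °C; then 13, −78 °C; AcOH quench at −78 °C
Reagents that add atoms: none
Why: Directed aldol addition of a polylithiated ortho-hydroxyacetophenone, a reaction type known for C-alkylated phloroacetophenones; the low temperature and cold acidic quench are meant to outrun silyl migration and retro-aldol cleavage, the silyl ethers survive where hydroxide-mediated Claisen–Schmidt conditions would strip them, and the new carbinol centre forms without control (racemic).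

**Step 9**
Reactants: 15 the racemic aldol
Product: 16 rac-6,8-diallyl-7,2'-bis(tert-butyldimethylsilyloxy)-5-hydroxy-4'-(2-methylbut-3-en-2-yloxy)-5'-vinylflavanone
Conditions: PPh3 (1.5 equiv), DIAD (1.5 equiv), THF, 0 °C to rt
Reagents that add atoms: none
Why: Intramolecular Mitsunobu etherification (6-exo-tet closure of ring C by either of the two equivalent ortho phenols), known for chromanones and flavanones; it is neutral and cold, any elimination to the 2',6'-dihydroxychalcone feeds the same flavanone by oxa-Michael closure, and C2 is racemic at this stage.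

**Step 10**
Reactants: 16 the racemic flavanone
Product: 17 (2S)-6,8-diallyl-7,2'-bis(tert-butyldimethylsilyloxy)-5-hydroxy-4'-(2-methylbut-3-en-2-yloxy)-5'-vinylflavanone
Conditions: [Cp*RhCl((R,R)-TsDPEN)] (1 mol %), HCO2H/Et3N, EtOAc, rt, stopped just past half conversion; chromatography
Reagents that add atoms: none
Why: Kinetic resolution of a racemic flavanone by Noyori-type asymmetric transfer hydrogenation, an established access to enantiopure flavanones: the catalyst's preference for the (4R)-alcohol matches the substrate's preference for the 2,4-cis alcohol only in the (2R)-enantiomer, which is reduced, while (2S)-17 remains and is separated from the more polar alcohol, and isolated olefins are inert to the coordinatively saturated rhodium hydride.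

**Step 11**
Reactants: 17 the (2S)-diallyl vinyl flavanone; 18 2-methylbut-2-ene
Product: 20 (2S)-7,2'-bis-O-(tert-butyldimethylsilyl)euchrenone a3, via diallyl chromene flavanone 19 (not isolated)
Conditions: second-generation Hoveyda–Grubbs catalyst (H2IMes)Cl2Ru=CH(C6H4-2-OiPr) (5 mol %), 1,4-benzoquinone (10 mol %), CH2Cl2 (0.02 M), 40 °C; then 18 (equal volume) added to the same flask, sealed tube, 40 °C
Reagents that add atoms: 2-methylbut-2-ene (18), CC=C(C)C
Why: The ruthenium carbene exchanges with the electron-rich C5' styrene to give an ortho-alkoxybenzylidene, which adds across the neighbouring vinyl group of the 1,1-dimethylallyl ether to a metallacyclobutane and collapses with loss of ethene; this is the ring-closing metathesis of 2-vinylaryl allyl ethers known for 2H-chromenes, it closes the six-membered ring D between C4'' and C3'', and the ring size enforces the cis olefin. Only then is 18 admitted in large excess, and the alkylidenes formed at the two allyl termini of 19 take up its isopropylidene half with release of propene, which is the standard cross-metathesis of allylarenes to prenylarenes. The selectivity needed is that the styrene closes the ring before an isopropylidene unit can cap it and that the ether vinyl group reacts only intramolecularly: the order of addition secures the first point, and the quaternary C2'' next to that vinyl group, which blocks intermolecular metathesis, secures the second. Allyl homodimers that may form in the dilute first phase are still disubstituted olefins and should be drawn back into the cycle by the excess of 18, whereas the trisubstituted prenyl olefins and the conjugated cis olefin of ring D are not reopened, so the product acts as a sink. 1,4-Benzoquinone intercepts ruthenium hydrides and should keep the allyl double bonds from moving into conjugation with ring A. No stereocentre is formed, and C2 is safe because the medium is neutral and aprotic.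

**Step 12**
Reactants: 20 (2S)-7,2'-bis-O-(tert-butyldimethylsilyl)euchrenone a3
Product: 21 euchrenone a3
Conditions: Bu4NF/AcOH (1:1, 2.5 equiv each), THF, 0 °C
Reagents that add atoms: none
Why: Fluoride-mediated cleavage of aryl silyl ethers; acetic acid protonates each phenoxide as it is released, which shuts off the base-induced ring opening to the chalcone that would racemise C2, and the olefins are inert.

**Compound list**
1 | 2,4,6-trihydroxyacetophenone | CC(=O)c1c(O)cc(O)cc1O | starting material
2 | allyl bromide | C=CCBr | starting material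
3 | 1-[2,4-bis(allyloxy)-6-hydroxyphenyl]ethanone | CC(=O)c1c(O)cc(OCC=C)cc1OCC=C | intermediate
4 | 1-(3,5-diallyl-2,4,6-trihydroxyphenyl)ethanone | CC(=O)c1c(O)c(CC=C)c(O)c(CC=C)c1O | intermediate
5 | 1-[3,5-diallyl-4-(tert-butyldimethylsilyloxy)-2,6-dihydroxyphenyl]ethanone | CC(=O)c1c(O)c(CC=C)c(O[Si](C)(C)C(C)(C)C)c(CC=C)c1O | intermediate
6 | 5-bromo-2,4-dihydroxybenzaldehyde | O=Cc1cc(Br)c(O)cc1O | starting material
7 | tributyl(vinyl)stannane | C=C[Sn](CCCC)(CCCC)CCCC | starting material
8 | 2,4-dihydroxy-5-vinylbenzaldehyde | O=Cc1cc(C=C)c(O)cc1O | intermediate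
9 | 2-methylbut-3-en-2-ol | CC(C)(O)C=C | starting material
10 | lithium 2-methylbut-3-en-2-olate (not isolated) | [Li+].CC(C)([O-])C=C | intermediate
11 | tert-butyl (2-methylbut-3-en-2-yl) carbonate | CC(C)(C)OC(=O)OC(C)(C)C=C | intermediate
12 | 2-hydroxy-4-(2-methylbut-3-en-2-yloxy)-5-vinylbenzaldehyde | O=Cc1cc(C=C)c(OC(C)(C)C=C)cc1O | intermediate
13 | 2-(tert-butyldimethylsilyloxy)-4-(2-methylbut-3-en-2-yloxy)-5-vinylbenzaldehyde | O=Cc1cc(C=C)c(OC(C)(C)C=C)cc1O[Si](C)(C)C(C)(C)C | intermediate
14 | trilithium enolate of 5 (not isolated) | [Li+].[Li+].[Li+].C=C([O-])c1c([O-])c(CC=C)c(O[Si](C)(C)C(C)(C)C)c(CC=C)c1[O-] | intermediate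
15 | rac-aldol of 5 and 13 (3-hydroxypropan-1-one) | C=CCc1c(O[Si](C)(C)C(C)(C)C)c(CC=C)c(O)c(C(=O)CC(O)c2cc(C=C)c(OC(C)(C)C=C)cc2O[Si](C)(C)C(C)(C)C)c1O | intermediate
16 | rac-6,8-diallyl-7,2'-bis(tert-butyldimethylsilyloxy)-5-hydroxy-4'-(2-methylbut-3-en-2-yloxy)-5'-vinylflavanone | C=CCc1c(O[Si](C)(C)C(C)(C)C)c(CC=C)c2c(c1O)C(=O)CC(c1cc(C=C)c(OC(C)(C)C=C)cc1O[Si](C)(C)C(C)(C)C)O2 | intermediate
17 | (2S)-6,8-diallyl-7,2'-bis(tert-butyldimethylsilyloxy)-5-hydroxy-4'-(2-methylbut-3-en-2-yloxy)-5'-vinylflavanone | C=CCc1c(O[Si](C)(C)C(C)(C)C)c(CC=C)c2c(c1O)C(=O)C[C@@H](c1cc(C=C)c(OC(C)(C)C=C)cc1O[Si](C)(C)C(C)(C)C)O2 | intermediate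
18 | 2-methylbut-2-ene | CC=C(C)C | starting material
19 | (2S)-6,8-diallyl-7-(tert-butyldimethylsilyloxy)-2-[7-(tert-butyldimethylsilyloxy)-2,2-dimethyl-2H-chromen-6-yl]-5-hydroxychroman-4-one (not isolated) | C=CCc1c(O[Si](C)(C)C(C)(C)C)c(CC=C)c2c(c1O)C(=O)C[C@@H](c1cc3c(cc1O[Si](C)(C)C(C)(C)C)OC(C)(C)C=C3)O2 | intermediate
20 | (2S)-7,2'-bis-O-(tert-butyldimethylsilyl)euchrenone a3 | CC(C)=CCc1c(O[Si](C)(C)C(C)(C)C)c(CC=C(C)C)c2c(c1O)C(=O)C[C@@H](c1cc3c(cc1O[Si](C)(C)C(C)(C)C)OC(C)(C)C=C3)O2 | intermediate
21 | euchrenone a3, (2S)-5,7-dihydroxy-2-(7-hydroxy-2,2-dimethyl-2H-chromen-6-yl)-6,8-bis(3-methylbut-2-enyl)chroman-4-one | CC(C)=CCc1c(O)c(CC=C(C)C)c2c(c1O)C(=O)C[C@@H](c1cc3c(cc1O)OC(C)(C)C=C3)O2 | target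

**Step count**
Total steps: 12.
Longest linear sequence: 8 steps (steps 4, 6, 7, 8, 9, 10, 11, 12; the ring A branch through steps 1, 2, 3 is equally long).

**Steps most likely to fail**

Step 10.
- Hydride transfer to a carbonyl group that is chelated by the 5-OH and enriched by two oxygen donors may be slow.
- The rate difference between the two enantiomers may also be too small, in which case the recovered ketone would not reach high enantiomeric purity.
- Fallback: the resolution becomes a physical separation. Setting out from 16, semi-preparative HPLC on an amylose tris(3,5-dimethylphenylcarbamate) stationary phase should deliver 17 directly, beside the (2R)-enantiomer F1.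
- F1 can be returned to 16 by base-catalysed ring opening and reclosure (i-Pr2NEt, warm MeCN) and resubmitted, so the route is rejoined at 17.

Step 8.
- The ortho silyl group of ring B may migrate to the newly formed lithium alkoxide.
- The adduct may revert by retro-aldol cleavage, or the triply charged enolate may be too poorly soluble and too unreactive.
- Fallback: a thermodynamic condensation without protecting groups, followed by late silylation, sets out from 4 and 12.
- The two are combined with LiN(SiMe3)2 (one equivalent per acidic proton and a slight excess) in THF, −78 °C to rt. This should drive addition and elimination through to the E-chalcone F2.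
- NaOAc in warm EtOH then closes ring C by oxa-Michael addition to the racemic trihydroxyflavanone F3.
- TBSCl (2.2 equiv) and imidazole in DMF silylate the 7- and 2'-hydroxyls while the chelated 5-OH stays free. The route is rejoined at 16.

Step 11.
- The catalyst may be held as a slowly turning-over chelated ortho-alkoxybenzylidene.
- The allyl double bonds may migrate into conjugation.
- Exchange may stay incomplete at one of the two allyl groups.
- Fallback: the two kinds of metathesis are separated in the sequence. Setting out from 13, ring closure with the same ruthenium catalyst in CH2Cl2, with no allyl groups and no 18 present, should give 7-(tert-butyldimethylsilyloxy)-2,2-dimethyl-2H-chromene-6-carbaldehyde F4.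
- Addition of enolate 14 at −78 °C gives the aldol F5, and Mitsunobu closure gives the racemic chromene flavanone F6.
- The transfer-hydrogenative resolution of step 10 then leaves the (2S)-ketone. The route is rejoined at 19, now isolated, which needs only the double cross-metathesis with 18 to reach 20.

**Further compounds**
F1 | step 10 | (2R)-6,8-diallyl-7,2'-bis(tert-butyldimethylsilyloxy)-5-hydroxy-4'-(2-methylbut-3-en-2-yloxy)-5'-vinylflavanone | C=CCc1c(O[Si](C)(C)C(C)(C)C)c(CC=C)c2c(c1O)C(=O)C[C@H](c1cc(C=C)c(OC(C)(C)C=C)cc1O[Si](C)(C)C(C)(C)C)O2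
F2 | step 8 | (E)-1-(3,5-diallyl-2,4,6-trihydroxyphenyl)-3-[2-hydroxy-4-(2-methylbut-3-en-2-yloxy)-5-vinylphenyl]prop-2-en-1-one | C=CCc1c(O)c(CC=C)c(O)c(C(=O)/C=C/c2cc(C=C)c(OC(C)(C)C=C)cc2O)c1O
F3 | step 8 | rac-6,8-diallyl-5,7,2'-trihydroxy-4'-(2-methylbut-3-en-2-yloxy)-5'-vinylflavanone | C=CCc1c(O)c(CC=C)c2c(c1O)C(=O)CC(c1cc(C=C)c(OC(C)(C)C=C)cc1O)O2
F4 | step 11 | 7-(tert-butyldimethylsilyloxy)-2,2-dimethyl-2H-chromene-6-carbaldehyde | O=Cc1cc2c(cc1O[Si](C)(C)C(C)(C)C)OC(C)(C)C=C2
F5 | step 11 | rac-1-[3,5-diallyl-4-(tert-butyldimethylsilyloxy)-2,6-dihydroxyphenyl]-3-[7-(tert-butyldimethylsilyloxy)-2,2-dimethyl-2H-chromen-6-yl]-3-hydroxypropan-1-one | C=CCc1c(O[Si](C)(C)C(C)(C)C)c(CC=C)c(O)c(C(=O)CC(O)c2cc3c(cc2O[Si](C)(C)C(C)(C)C)OC(C)(C)C=C3)c1O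
F6 | step 11 | rac-6,8-diallyl-7-(tert-butyldimethylsilyloxy)-2-[7-(tert-butyldimethylsilyloxy)-2,2-dimethyl-2H-chromen-6-yl]-5-hydroxychroman-4-one | C=CCc1c(O[Si](C)(C)C(C)(C)C)c(CC=C)c2c(c1O)C(=O)CC(c1cc3c(cc1O[Si](C)(C)C(C)(C)C)OC(C)(C)C=C3)O2
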